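The constants of this flask set up a race between two losses, and the catalyst loading cancels out of it.

    reagent + free catalyst + right-handed substrate → free catalyst + right-handed product (k1 = 11000 M⁻² s⁻¹)
    left-handed substrate ⇌ right-handed substrate (k2 = 0.035 s⁻¹)
    2 free catalyst → spent catalyst (k3 = 990 M⁻¹ s⁻¹)
    reagent + free catalyst + left-handed substrate → free catalyst + left-handed product (k4 = 6.0 × 10⁵ M⁻² s⁻¹)

left-handed substrate 2.0 mM; reagent 3.00 equiv; free catalyst 2.9 mol%; right-handed substrate 2.0 mM

- the form that holds most of the catalyst when 20% of the left-handed substrate and right-handed substrate together are converted (free catalyst / spent catalyst)
- its share of the catalyst then

Follow one free catalyst at its fork. It can turn over left-handed substrate, on a path faster than the right-handed one by a selectivity factor of 54.5, or it can meet a second free catalyst. Hold c(reagent) at its charge of 6.00 mM. Then c(left-handed substrate) falls in relative terms at 6.0 × 10⁵ M⁻² s⁻¹ times c(reagent) times c(free catalyst), and c(free catalyst) falls in relative terms at twice 990 M⁻¹ s⁻¹ times c(free catalyst). Since c(free catalyst) stands in both, it cancels from their quotient. That quotient, the race ratio, is 1.82, so with c(reagent) held at its charge, left-handed substrate falls faster in relative terms than free catalyst.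

This reckoning sets racemisation aside and sends the turnover down the left-handed path. A conversion of 20% of both substrates together then leaves 60.0% of the left-handed charge. The free share is that fraction raised to one over the race ratio, 75.5%. A neighbouring flask, the same charge with the catalyst loss taken away, keeps its catalyst, so at this conversion it should run 1.32 times as fast. The race ratio also grows with c(reagent), and that should add 0.281 to the apparent order in reagent at this conversion.

The forecast says free catalyst at 74%, a little below this reckoning, on the grounds that “about three quarters is still free”.

The simulation gives free catalyst at 74.7%, reached at 2.95 s, with spent catalyst at 25.3%. So, at a race ratio of 1.82, a quarter of the catalyst has left the flask's work by this point, and the neighbouring flask, with the catalyst loss taken away, runs at 1.33 times the actual rate at that conversion. The loss path is what raises the apparent order in reagent at that conversion from 1.1 to 1.4, a difference of 0.300.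

(All constants belong to no real substance; no experiment stands behind them.)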